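## Retrosynthetic overview

- The two carbinol centres have opposite sense: the free one on the acid half is (8S), the acylated one is (4R). One (S)-hydroxyalkylresorcinol therefore serves both halves if the ester alkyl C–O bond is made with inversion; this is the key disconnection.
- The acid half comes from the same (S)-monomer by ring formylation, in which the carbinol is masked as a formate in the same operation, then aldehyde oxidation.
- The (S)-monomer comes from (S)-undec-10-en-4-ol and 5-bromobenzene-1,3-diol by hydroboration and B-alkyl Suzuki–Miyaura coupling.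
- The alkenol comes from hex-5-enyl Grignard opening of (S)-2-propyloxirane, the only source of chirality.
- No ring is formed in the route; both benzene rings are bought as 5-bromobenzene-1,3-diol.

Assumption: reagents such as 9-BBN, Tf2O and (2-hydroxybenzyl)diphenylphosphine oxide are bought; only compounds that give atoms to the target are numbered.

## Route

Step 1
Reactants: 1 6-bromohex-1-ene; 2 (2S)-2-propyloxirane
Product: 4 (4S)-undec-10-en-4-ol, via hex-5-en-1-ylmagnesium bromide 3 (not isolated)
Conditions: Mg, THF, 23 → 40 °C; then CuI (10 mol%), 2, THF, −30 → 0 °C; sat. aq NH4Cl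
Reagents that add atoms: none
Why: Grignard formation followed by copper-catalysed SN2 opening of the terminal epoxide at its unsubstituted carbon leaves the C–O stereocentre of 2 untouched, so the (S) carbinol is taken from the chiral pool.

Step 2
Reactants: 4 (4S)-undec-10-en-4-ol; 5 5-bromobenzene-1,3-diol
Product: 7 5-[(8S)-8-hydroxyundecyl]benzene-1,3-diol, via B-alkyl-9-BBN O-borinate 6 (not isolated)
Conditions: 9-BBN (2.3 equiv), THF, 0 → 23 °C; then 5, Pd(OAc)2 (3 mol%), SPhos (6 mol%), 3 M aq K3PO4, THF, 65 °C
Reagents that add atoms: none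
Why: Anti-Markovnikov hydroboration of the terminal alkene (the hydroxyl is masked in the flask as its O-borinate) followed by B-alkyl Suzuki–Miyaura coupling forms the aryl–CH2 bond far from the carbinol, and the electron-rich biarylphosphine allows oxidative addition into the deprotonated bromoresorcinol.

Step 3
Reactants: 7 5-[(8S)-8-hydroxyundecyl]benzene-1,3-diol
Product: 9 (4S)-11-(2-formyl-3,5-dihydroxyphenyl)undecan-4-yl formate, via bis-iminium dichloride 8 (not isolated)
Conditions: POCl3 (3 equiv), DMF, 0 → 20 °C; then aq NaOAc, 0 → 23 °C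
Reagents that add atoms: N,N-dimethylformamide (CN(C)C=O); water (O)
Why: Vilsmeier–Haack formylation of 5-alkylresorcinols goes para to one hydroxyl and ortho to the alkyl chain, and the same reagent converts the secondary alcohol into an alkoxymethyleneiminium ion that hydrolyses with the C–O bond intact to the formate, which protects the (S) carbinol with retention.

Step 4
Reactants: 9 (4S)-11-(2-formyl-3,5-dihydroxyphenyl)undecan-4-yl formate
Product: 10 2-[(8S)-8-(formyloxy)undecyl]-4,6-dihydroxybenzoic acid
Conditions: NaClO2, NaH2PO4, DMSO/H2O, 0 → 15 °C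
Reagents that add atoms: sodium chlorite ([Na+].[O-]Cl=O)
Why: Pinnick (Lindgren) chlorite oxidation converts the aldehyde to the acid at about pH 4, with DMSO scavenging hypochlorite so the resorcinol ring is not chlorinated, the formate survives, and the decarboxylation-prone acid is never heated.

Step 5
Reactants: 10 2-[(8S)-8-(formyloxy)undecyl]-4,6-dihydroxybenzoic acid; 7 5-[(8S)-8-hydroxyundecyl]benzene-1,3-diol
Product: 13 (4R)-11-(3,5-dihydroxyphenyl)undecan-4-yl 2,4-dihydroxy-6-[(8S)-8-hydroxyundecyl]benzoate (target), via alkoxyphosphonium triflate 11 (not isolated), via O-formyl ester 12 (not isolated)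
Conditions: (2-hydroxybenzyl)diphenylphosphine oxide (1.3 equiv), Tf2O (1.2 equiv), 2,6-lutidine, CH2Cl2, −40 → 0 °C; 7 (1.3 equiv), 0 °C; 10 (1.0 equiv), 2,6-lutidine, CH2Cl2/MeCN, 0 → 23 °C; then NH3, MeOH, 0 °C
Reagents that add atoms: none
Why: Proposed new method: a stoichiometric, azo-free, pKa-gated Mitsunobu-type esterification in which the preformed strained cyclic oxyphosphonium salt 2,2-diphenyl-3H-1,2-benzoxaphosphol-2-ium triflate is opened at phosphorus by the aliphatic hydroxyl of 7 to give alkoxyphosphonium 11 (phenols can only give aryloxyphosphonium ions, which revert), 2,6-lutidine (conjugate acid pKa about 6.7) ionises only the carboxyl group of 10 (pKa about 3.5) and not the phenols (pKa above 8), and the di-ortho-substituted carboxylate, poor at acyl transfer, displaces the phosphine oxide by SN2 at carbon with inversion from (S) to (R), after which ammonia removes the formate without attacking the hindered salicylate ester; the closest known reaction types are the Mitsunobu reaction and the phosphine-oxide-catalysed redox-neutral dehydrative substitution, which runs through the same cyclic oxyphosphonium ion but is established only at reflux with strongly acidic pronucleophiles.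

## Compound list

1 | 6-bromohex-1-ene | C=CCCCCBr | starting material
2 | (2S)-2-propyloxirane | CCC[C@H]1CO1 | starting material
3 | hex-5-en-1-ylmagnesium bromide | C=CCCCC[Mg]Br | intermediate
4 | (4S)-undec-10-en-4-ol | CCC[C@H](O)CCCCCC=C | intermediate
5 | 5-bromobenzene-1,3-diol | Oc1cc(O)cc(Br)c1 | starting material
6 | 9-{(8S)-8-[(9-borabicyclo[3.3.1]nonan-9-yl)oxy]undecyl}-9-borabicyclo[3.3.1]nonane | CCC[C@H](OB1C2CCCC1CCC2)CCCCCCCB1C2CCCC1CCC2 | intermediate
7 | 5-[(8S)-8-hydroxyundecyl]benzene-1,3-diol | CCC[C@H](O)CCCCCCCc1cc(O)cc(O)c1 | intermediate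
8 | N-[(2-{(8S)-8-[(dimethyliminio)methoxy]undecyl}-4,6-dihydroxyphenyl)methylidene]-N-methylmethanaminium dichloride | CCC[C@H](OC=[N+](C)C)CCCCCCCc1cc(O)cc(O)c1C=[N+](C)C.[Cl-].[Cl-] | intermediate
9 | (4S)-11-(2-formyl-3,5-dihydroxyphenyl)undecan-4-yl formate | CCC[C@H](OC=O)CCCCCCCc1cc(O)cc(O)c1C=O | intermediate
10 | 2-[(8S)-8-(formyloxy)undecyl]-4,6-dihydroxybenzoic acid | CCC[C@H](OC=O)CCCCCCCc1cc(O)cc(O)c1C(=O)O | intermediate
11 | {[(4S)-11-(3,5-dihydroxyphenyl)undecan-4-yl]oxy}[(2-hydroxyphenyl)methyl]diphenylphosphonium trifluoromethanesulfonate | CCC[C@H](O[P+](c1ccccc1)(c1ccccc1)Cc1ccccc1O)CCCCCCCc1cc(O)cc(O)c1.[O-]S(=O)(=O)C(F)(F)F | intermediate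
12 | (4R)-11-(3,5-dihydroxyphenyl)undecan-4-yl 2-[(8S)-8-(formyloxy)undecyl]-4,6-dihydroxybenzoate | CCC[C@H](OC=O)CCCCCCCc1cc(O)cc(O)c1C(=O)O[C@H](CCC)CCCCCCCc1cc(O)cc(O)c1 | intermediate
13 | (4R)-11-(3,5-dihydroxyphenyl)undecan-4-yl 2,4-dihydroxy-6-[(8S)-8-hydroxyundecyl]benzoate | CCC[C@H](O)CCCCCCCc1cc(O)cc(O)c1C(=O)O[C@H](CCC)CCCCCCCc1cc(O)cc(O)c1 | target

## Step count and risk

Total step count: 5. Longest linear sequence: 5 (1 and 2 → 4 → 7 → 9 → 10 → 13); compound 7 is used twice, as precursor of the acid and as the alcohol partner.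

The three steps most likely to fail:

**Step 5 (the proposed new esterification).** The oxyphosphonium reagent may be held up by the phenols, or the lutidinium carboxylate may be too weak a nucleophile. The fallback sets out from 10 and 7 and uses the classical Mitsunobu redox condensation (PPh3, DIAD, THF, 0 → 23 °C), which is known to esterify unprotected 2,4-dihydroxy-6-alkylbenzoic acids at the carboxyl group. Here the alcohol is activated by an external phosphine/azodicarboxylate couple in the presence of the acid, through the ion pair {[(4S)-11-(3,5-dihydroxyphenyl)undecan-4-yl]oxy}triphenylphosphonium 2-[(8S)-8-(formyloxy)undecyl]-4,6-dihydroxybenzoate F1, which collapses with inversion. It comes back to the route at 12, which is deformylated with NH3/MeOH as in step 5.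

**Step 3 (double-duty Vilsmeier reaction).** The activated carbinol may be chlorinated, or formate formation may be incomplete. The fallback sets out from 7 and separates protection from ring formylation. Formic acid (98%, 23 → 40 °C) esterifies only the aliphatic hydroxyl, by Fischer esterification with retention, to give (4S)-11-(3,5-dihydroxyphenyl)undecan-4-yl formate F2. A Vilsmeier–Haack reaction with one equivalent of reagent then formylates only the ring, through N-({2-[(8S)-8-(formyloxy)undecyl]-4,6-dihydroxyphenyl}methylidene)-N-methylmethanaminium chloride F3, which is hydrolysed with aq NaOAc. It comes back to the route at 9.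

**Step 2 (B-alkyl Suzuki coupling of an unprotected bromoresorcinol).** The phenoxide form of 5 may undergo oxidative addition too slowly. The fallback sets out from 4 (through borane 6) and couples with commercial 1-bromo-3,5-bis(benzyloxy)benzene (PdCl2(dppf), aq K3PO4, THF, 65 °C) to give (4S)-11-[3,5-bis(benzyloxy)phenyl]undecan-4-ol F4. Hydrogenolysis (H2, Pd/C, EtOAc/MeOH, 23 °C) then frees the phenols, and the route is rejoined at 7.

## Further compounds

F1 | step 5 | {[(4S)-11-(3,5-dihydroxyphenyl)undecan-4-yl]oxy}triphenylphosphonium 2-[(8S)-8-(formyloxy)undecyl]-4,6-dihydroxybenzoate | CCC[C@H](O[P+](c1ccccc1)(c1ccccc1)c1ccccc1)CCCCCCCc1cc(O)cc(O)c1.CCC[C@H](OC=O)CCCCCCCc1cc(O)cc(O)c1C(=O)[O-]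
F2 | step 3 | (4S)-11-(3,5-dihydroxyphenyl)undecan-4-yl formate | CCC[C@H](OC=O)CCCCCCCc1cc(O)cc(O)c1
F3 | step 3 | N-({2-[(8S)-8-(formyloxy)undecyl]-4,6-dihydroxyphenyl}methylidene)-N-methylmethanaminium chloride | CCC[C@H](OC=O)CCCCCCCc1cc(O)cc(O)c1C=[N+](C)C.[Cl-]
F4 | step 2 | (4S)-11-[3,5-bis(benzyloxy)phenyl]undecan-4-ol | CCC[C@H](O)CCCCCCCc1cc(OCc2ccccc2)cc(OCc2ccccc2)c1
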